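All runs are calculated for an exercise; scatter was added.

Open the ledger on this flask.

| flask | starting material | reagent in the second phase | protic impurity | remark | time | volume of the second phase over the first |
|---|---|---|---|---|---|---|
| Saturday's | 0.10 M | 0.095 M | 0.030 M | the very flask that is asked about, followed so far |  |  |
| flask | 0.10 M | 0.0950 M | 0.0300 M |  | 1.0 h | 2.0 |

- Saturday's (time / min: target / %): 2.00: 0; 6.00: 2; 12.0: 6; 15.0: 8; 25.0: 14

(readings scatter by 1.5 percentage points)

- in the second phase: reagent in the second phase; everything else is in the first
- charges count per volume of the first phase; a concentration in a rate is the amount of a species over the volume of its own phase; every rate counts per litre of the first phase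
- the earlier runs hold the two phases in the same ratio of volumes as the flask asked about

- dusk: doubling the amount of reagent in the second phase, all else as stated
- spring: doubling the transfer coefficient of the reagent in the second phase, all else as stated

- target at 1.0 h, in percent of the starting material charged
- the change that raises the amount of target at 1.0 h, in percent of the starting material charged most ("none" if none brings more than 2 percentage points) (dusk / spring / none)
- amount of target at 1.0 h, in percent of the starting material charged, after dusk

1. Enter the impurity first. Its claim is protic impurity charged over starting material charged: 30.0%. Assume that it attacks starting material, one for one, and book it there.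

2. That leaves a free share of 70.0%, less than the 95.0% that the reagent charge covers. So in this ledger starting material is the limiting reagent.

3. Read the target entry. From 6.00 min to 25.0 min target climbs by 0.00632 min⁻¹ as a fraction of the charge, a reading with 1.5 percentage points of scatter on each point. Drawn back to zero, that line gives a lag of 2.83 min.

4. Price the lag. Treat it as reagent crossing over. Wiping it out is worth 1.8 points, less than the 2 points mark, so set spring aside.

5. Run the free share down as a pseudo-first-order decay, with reagent held steady. Its rate constant is 0.00902 min⁻¹, so my target at 1.0 h is 28.2%.

6. Double the constant for dusk, assuming the rate follows the reagent. That gives 45.0%, a gain above the mark, so commit to dusk.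

The forecast, which reads the lag differently as “the protic impurity eating 0.03 M of reagent first”, gives 30%, dusk and 58%.

The flask gives 25.1%. Dusk gains 17 points and reaches 42.2%, spring gains 0.47 points, and the best change is dusk.

    starting material + protic impurity → quenched substrate (k = 0.0210 M⁻¹ s⁻¹)
    reagent in the reaction phase ⇌ reagent in the second phase, rate k2*([reagent in the reaction phase] - [reagent in the second phase]/K2) per volume of the first phase (partition coefficient = 0.440, kL = 0.00390 s⁻¹)
    starting material + reagent in the reaction phase → target (k = 0.00280 M⁻¹ s⁻¹)

At 1.00 h this flask holds quenched substrate 29.7%, close to the claim of 30.0%, with protic impurity at 0.999% of its own charge. Now take a neighbour flask charged with 0.12 M of protic impurity, all else as in this flask. Its claim is 120%, more than the charge of starting material. At 1.00 h that neighbour holds quenched substrate 90.1%, protic impurity 24.9% of its own charge, starting material 2.26% and target 7.65%.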